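A rate of rise cannot be read from the late readings, since from the first of them to the last each run changes by less than its scatter of 2 percentage points. The zeta run gives 36 % at 6.00 min and 35 % at 12.0 min, and the alpha run gives 41 % at 2.50 min and 40 % at 12.0 min. Like a step response past its time constant, each run reads as a plateau, and the two levels read apart.

| flask | Z | G | remark | time | volume of the second phase over the first |
|---|---|---|---|---|---|
| zeta | 0.050 M | 2.5 equiv | run made earlier |  |  |
| alpha | 0.20 M | 2.5 equiv | run made earlier |  |  |
| flask | 0.10 M | 2.50 equiv |  | 12 min | 1.0 |

| zeta: time / min | zeta: L / % | alpha: time / min | alpha: L / % |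
|---|---|---|---|
| 1.00 | 25 | 2.50 | 41 |
| 3.00 | 29 | 5.00 | 43 |
| 6.00 | 36 | 8.00 | 38 |
| 8.00 | 37 | 10.0 | 42 |
| 12.0 | 35 | 12.0 | 40 |

(standard deviation of a reading: 2 percentage points)

* how much L there is at 12 min, in percent of the Z charged
* the change that raises the amount of L at 12 min, in percent of the Z charged most ("none" if none brings more than 2 percentage points) (south / north / none)
* amount of L at 12 min, in percent of the Z charged, after south

- in the second phase: G; everything else is in the first
- charges count per volume of the first phase; a concentration in a rate is the amount of a species over the volume of its own phase; every rate counts per litre of the first phase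
- the numbers in the tables scatter by 2 percentage points (one standard deviation)
- the earlier runs hold the two phases in the same ratio of volumes as the flask asked about

- south: doubling the amount of G, all else as stated
- north: doubling the transfer coefficient of G, all else as stated

The flask lies between the two runs in c(Z), at the same equivalents of G, so its plateau can be reckoned from how the level moves with each doubling of c(Z). From zeta to alpha is two doublings, and the flask is one doubling above zeta. The readings at 12 min give a first estimate:

step = (40 % − 35 %) / 2 = 2.5 points

L in the flask = 35 % + 2.5 points = 37.5 %

The weak link is the use of single readings, which leaves this step uncertain by 1.4 points. Averaging the flat stretches repairs it: zeta from 6.00 min on gives 36.0 %, and all of alpha gives 40.8 %. The plateau step, the change in final L per doubling of c(Z) at fixed equivalents of G, becomes: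

step = (40.8 % − 36.0 %) / 2 = 2.4 points, uncertain by 0.73 points

L in the flask = 36.0 % + 2.4 points = 38.4 %

This step says nothing about south or north, which change G and its transfer instead of c(Z).

The forecast, reasoning that “The ceiling depends only weakly on concentration”, gives 38.5 %, against this reckoning of 38.4 % from the same readings. It names south as the best change, with 41.5 % after it.

The flask gives 37.6 % at 12 min. South is best, with a change of 4.7 points to 42.3 %, against −1.9 points for north.

    X ⇌ G, rate k1*([X] - [G]/K1) per volume of the first phase (partition coefficient = 0.420, kL = 0.0290 s⁻¹)
    Z + X → L (k = 0.140 M⁻¹ s⁻¹)
    X + L → E (k = 0.0970 M⁻¹ s⁻¹)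
    2 X → J (k = 0.570 M⁻¹ s⁻¹)

The forecast stands, and the flask does sit on a plateau: L is 37.7 % at 24.0 min. At 12.0 min, Z is 52.1 % of its charge and G is 0.0108 % of its own. The flask lies 1.6 points above the zeta average of 36.0 %, against a step of 2.4 points. The neighbouring flask at 0.025 M has the same equivalents and lies one doubling below zeta, so the step puts it at 36.0 % − 2.4 points = 33.6 %. That flask gives 32.7 %, with 61 % of its Z still there.

The earlier runs and the new flask stem from a simulated flask with made-up constants; scatter was added.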